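**Plan**

- Retrosynthesis: with the three phenolic MOM ethers (O3, O2', O4') put back, the benzophenone is cut at two bonds of ring B at once, C1'–C(=O) and C6'–O. This leads to the ring A acid, 3-(methoxymethoxy)-2-prenylbenzoic acid, and a ring B aryne carried as its ortho-silylaryl triflate.
- What permits this cut: on ring B the acyl carbon C1' and the hydroxyl carbon C6' are neighbours, C6' borders the only ring CH (C5'), and C1' borders the C2' oxygen, which polarises a C1'–C6' aryne in the required sense.
- Forward, ring B fragment from phloroglucinol: two MOM ethers, a TIPS ether, prenylation at C3' between the MOM ethers, carbamate-directed silylation at C1', triflate. Ring A fragment from 3-hydroxybenzaldehyde: MOM ether, prenylation at C2, oxidation to the acid.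
- The two arenes are joined in step 11 by insertion of the aryne into the carboxylate C–O bond; no ring is formed at any stage; acid methanolysis of the MOM ethers ends the route.
- Stereochemistry: cudraphenone D has no stereocentre and no stereogenic double bond, so nothing has to be set.

Key step: step 11

Remark on the chemistry: ring A is the benzoyl ring (C1 bears the carbonyl, C2 the prenyl group, C3 the hydroxyl). Ring B is the phloroglucinol ring (C1' acyl, C2', C4', C6' oxygen, C3' prenyl, C5' hydrogen). Prenyl = 3-methylbut-2-en-1-yl, MOM = methoxymethyl. 3-Hydroxybenzaldehyde is assumed as the ring A starting material, so that the formyl group can steer metalation to C2 before it is oxidised to the acid.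

**Route**

Step 1
Reactants: 1 phloroglucinol (benzene-1,3,5-triol)
Product: 2 3,5-bis(methoxymethoxy)phenol
Conditions: MOMCl (2.0 equiv), i-Pr2NEt (2.2 equiv), DMF, 0 °C to rt; chromatography
Reagents that add atoms: chloromethyl methyl ether (MOMCl), COCCl
Why: Williamson-type O-alkylation of the phenoxide with the hard electrophile MOMCl should give the bis-ether as the main component of a statistical mixture, separable from the mono- and tris-ethers by chromatography.

Step 2
Reactants: 2 3,5-bis(methoxymethoxy)phenol
Product: 3 [3,5-bis(methoxymethoxy)phenoxy]triisopropylsilane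
Conditions: TIPSCl (1.2 equiv), imidazole (2 equiv), DMF, rt
Reagents that add atoms: chlorotriisopropylsilane (TIPSCl), CC(C)[Si](Cl)(C(C)C)C(C)C
Why: Imidazole-promoted silyl ether formation caps the remaining phenol with a bulky, non-coordinating group that survives n-BuLi and shields its own ortho positions in the next step.

Step 3
Reactants: 3 [3,5-bis(methoxymethoxy)phenoxy]triisopropylsilane; 4 prenyl bromide (1-bromo-3-methylbut-2-ene)
Product: 6 [3,5-bis(methoxymethoxy)-4-(3-methylbut-2-en-1-yl)phenoxy]triisopropylsilane, via aryllithium 5 (not isolated)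
Conditions: n-BuLi (1.2 equiv), THF, 0 °C to rt; then prenyl bromide (1.5 equiv), −78 °C to rt
Reagents that add atoms: prenyl bromide (compound 4), CC(C)=CCBr
Why: Directed ortho-lithiation, in which the two MOM ethers cooperate to make the C–H between them the most acidic ring position while the TIPS ether blocks its neighbours, followed by SN2 alkylation of the chelated aryllithium at the primary carbon of prenyl bromide.

Step 4
Reactants: 6 [3,5-bis(methoxymethoxy)-4-(3-methylbut-2-en-1-yl)phenoxy]triisopropylsilane
Product: 7 3,5-bis(methoxymethoxy)-4-(3-methylbut-2-en-1-yl)phenol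
Conditions: TBAF (1.1 equiv), THF, 0 °C; aq NH4Cl
Reagents that add atoms: none
Why: Fluoride-mediated desilylation of an aryl silyl ether, driven by the Si–F bond, leaves the MOM acetals and the olefin untouched and gives a phenol that is symmetric about the O–C6'/C3' axis.

Step 5
Reactants: 7 3,5-bis(methoxymethoxy)-4-(3-methylbut-2-en-1-yl)phenol
Product: 8 3,5-bis(methoxymethoxy)-4-(3-methylbut-2-en-1-yl)phenyl N-isopropylcarbamate
Conditions: i-PrNCO (1.5 equiv), Et3N (0.2 equiv), CH2Cl2, rt
Reagents that add atoms: isopropyl isocyanate, CC(C)N=C=O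
Why: Amine-catalysed addition of the phenol to the isocyanate (carbamoylation) installs an N–H carbamate that can direct metalation after N-silylation and can later be removed under mild base.

Step 6
Reactants: 8 3,5-bis(methoxymethoxy)-4-(3-methylbut-2-en-1-yl)phenyl N-isopropylcarbamate
Product: 12 3,5-bis(methoxymethoxy)-4-(3-methylbut-2-en-1-yl)-2-(trimethylsilyl)phenyl N-isopropylcarbamate, via N-silyl carbamate 9 (not isolated), via lithiated carbamate 10 (not isolated), via disilyl carbamate 11 (not isolated)
Conditions: TBSOTf (1.1 equiv), TMEDA (1.1 equiv), Et2O, 0 °C to rt; then TMEDA (2 equiv), n-BuLi (2 equiv), −78 °C; then TMSCl, −78 °C to rt; then cold aq NaHSO4, brief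
Reagents that add atoms: chlorotrimethylsilane (TMSCl), C[Si](C)(C)Cl
Why: Directed ortho-metalation, in which N-silylation turns the carbamate into a strong directing group without an acidic proton and the two free ring positions are equivalent by symmetry and each flanked by carbamate and MOM ether, so that lithiation and TMSCl quench should place silicon at C1' before the N–Si bond is hydrolysed on work-up.

Step 7
Reactants: 12 3,5-bis(methoxymethoxy)-4-(3-methylbut-2-en-1-yl)-2-(trimethylsilyl)phenyl N-isopropylcarbamate
Product: 14 3,5-bis(methoxymethoxy)-4-(3-methylbut-2-en-1-yl)-2-(trimethylsilyl)phenyl trifluoromethanesulfonate, via silylphenol 13 (not isolated)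
Conditions: DBU (1.5 equiv), Et2NH (1.2 equiv), MeCN, 40 °C; then PhNTf2 (1.5 equiv), rt
Reagents that add atoms: N-phenylbis(trifluoromethanesulfonimide) (PhNTf2), O=S(=O)(N(c1ccccc1)S(=O)(=O)C(F)(F)F)C(F)(F)F
Why: Base-induced E1cB cleavage of the N–H carbamate, with the isocyanate captured by Et2NH as a urea, frees the ortho-silyl phenoxide, which is sulfonylated in the same flask by PhNTf2 to the ortho-silylaryl triflate without exposure to acid.

Step 8
Reactants: 15 3-hydroxybenzaldehyde
Product: 16 3-(methoxymethoxy)benzaldehyde
Conditions: MOMCl (1.3 equiv), i-Pr2NEt (1.5 equiv), CH2Cl2, 0 °C to rt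
Reagents that add atoms: chloromethyl methyl ether (MOMCl), COCCl
Why: O-alkylation of the phenol with MOMCl under amine base gives the ether that will both protect O3 and direct metalation, and the aldehyde does not react.

Step 9
Reactants: 16 3-(methoxymethoxy)benzaldehyde; 4 prenyl bromide
Product: 20 3-(methoxymethoxy)-2-(3-methylbut-2-en-1-yl)benzaldehyde, via amino alkoxide 17 (not isolated), via lithiated amino alkoxide 18 (not isolated), via prenylated amino alkoxide 19 (not isolated)
Conditions: Me2NCH2CH2NHMe (1.1 equiv), n-BuLi (1.05 equiv), THF, −20 °C; then 16; then n-BuLi (3 equiv), −20 °C; then prenyl bromide (excess), −78 °C to rt; aq NH4Cl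
Reagents that add atoms: prenyl bromide (compound 4), CC(C)=CCBr
Why: Directed ortho-lithiation through an in situ α-amino alkoxide, in which the lithium amide adds to and masks the aldehyde, the alkoxide and the MOM ether both direct n-BuLi to C2 between them, the aryllithium is alkylated by prenyl bromide (SN2), and aqueous work-up releases the aldehyde.

Step 10
Reactants: 20 3-(methoxymethoxy)-2-(3-methylbut-2-en-1-yl)benzaldehyde
Product: 21 3-(methoxymethoxy)-2-(3-methylbut-2-en-1-yl)benzoic acid
Conditions: NaClO2 (3 equiv), NaH2PO4 (3 equiv), 2-methyl-2-butene (20 equiv), t-BuOH/H2O, 0 °C to rt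
Reagents that add atoms: sodium chlorite (NaClO2), [Na+].[O-]Cl=O
Why: Pinnick oxidation converts the aldehyde into the acid at a buffered pH that the MOM acetal tolerates, and the large excess of 2-methyl-2-butene intercepts hypochlorous acid before it can attack the prenyl double bond.

Step 11
Reactants: 21 3-(methoxymethoxy)-2-(3-methylbut-2-en-1-yl)benzoic acid; 14 3,5-bis(methoxymethoxy)-4-(3-methylbut-2-en-1-yl)-2-(trimethylsilyl)phenyl trifluoromethanesulfonate
Product: 24 3,2',4'-tri-O-MOM cudraphenone D ([2-hydroxy-4,6-bis(methoxymethoxy)-5-(3-methylbut-2-en-1-yl)phenyl][3-(methoxymethoxy)-2-(3-methylbut-2-en-1-yl)phenyl]methanone), via cesium carboxylate 22 (not isolated), via aryne 23 (not isolated)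
Conditions: 21 (1.5 equiv), Cs2CO3 (0.75 equiv), MeOH, rt, evaporate and dry under vacuum; then 14 (1.0 equiv), CsF (3 equiv, dried), THF, 125 °C, sealed tube; aq NH4Cl
Reagents that add atoms: none
Why: Fluoride removes the trimethylsilyl group and triflate leaves, so that aryne 23 forms in the presence of the dry cesium carboxylate 22; the carboxylate oxygen adds to the aryne, the resulting ortho-aryl anion attacks the neighbouring ester carbonyl, and the four-membered alkoxide collapses by C–O cleavage to the ortho-acyl phenoxide, which is the known insertion of arynes from ortho-silylaryl triflates into the C–O bond of carboxylic acids. No permanent ring is closed, the only cyclic species being the transient benzoxetene alkoxide formed by 4-exo-trig attack, and no stereocentre is created. The step needs oxygen at C6' and acyl at C1': the inductively withdrawing C2' alkoxy group distorts the aryne so that the nucleophile enters at the remote, unhindered C6' next to C5'–H while negative charge develops at C1' beside that oxygen, as with 3-alkoxybenzynes in general. Using the preformed anhydrous cesium salt with no free acid leaves the aryl anion no proton to pick up, so acyl transfer should outrun formation of the simple aryl ester, and keeping the aryne precursor as the limiting component should suppress O-arylation of the product phenoxide.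

Step 12
Reactants: 24 3,2',4'-tri-O-MOM cudraphenone D
Product: 25 cudraphenone D ([3-hydroxy-2-(3-methylbut-2-en-1-yl)phenyl][2,4,6-trihydroxy-3-(3-methylbut-2-en-1-yl)phenyl]methanone)
Conditions: aq HCl (3 M)/MeOH 1:4, rt to 40 °C
Reagents that add atoms: none
Why: Acid-catalysed acetal cleavage (transacetalisation to dimethoxymethane) should remove all three MOM ethers, the one at O2' assisted by the neighbouring carbonyl group, while dilute acid and low temperature keep the prenyl groups from being protonated and cyclised onto the adjacent phenols.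

**Compound list**

1 | phloroglucinol | Oc1cc(O)cc(O)c1 | starting material
2 | 3,5-bis(methoxymethoxy)phenol | COCOc1cc(O)cc(OCOC)c1 | intermediate
3 | [3,5-bis(methoxymethoxy)phenoxy]triisopropylsilane | COCOc1cc(OCOC)cc(O[Si](C(C)C)(C(C)C)C(C)C)c1 | intermediate
4 | prenyl bromide (1-bromo-3-methylbut-2-ene) | CC(C)=CCBr | starting material
5 | [2,6-bis(methoxymethoxy)-4-(triisopropylsilyloxy)phenyl]lithium (formed in the flask) | COCOc1cc(O[Si](C(C)C)(C(C)C)C(C)C)cc(OCOC)c1[Li] | intermediate
6 | [3,5-bis(methoxymethoxy)-4-(3-methylbut-2-en-1-yl)phenoxy]triisopropylsilane | CC(C)=CCc1c(OCOC)cc(O[Si](C(C)C)(C(C)C)C(C)C)cc1OCOC | intermediate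
7 | 3,5-bis(methoxymethoxy)-4-(3-methylbut-2-en-1-yl)phenol | CC(C)=CCc1c(OCOC)cc(O)cc1OCOC | intermediate
8 | 3,5-bis(methoxymethoxy)-4-(3-methylbut-2-en-1-yl)phenyl N-isopropylcarbamate | CC(C)=CCc1c(OCOC)cc(OC(=O)NC(C)C)cc1OCOC | intermediate
9 | N-(tert-butyldimethylsilyl) derivative of carbamate 8 (formed in the flask) | CC(C)=CCc1c(OCOC)cc(OC(=O)N(C(C)C)[Si](C)(C)C(C)(C)C)cc1OCOC | intermediate
10 | 2-lithio derivative of 9 (formed in the flask) | CC(C)=CCc1c(OCOC)cc(OC(=O)N(C(C)C)[Si](C)(C)C(C)(C)C)c([Li])c1OCOC | intermediate
11 | 2-(trimethylsilyl) derivative of 9, N-silyl group still in place (formed in the flask) | CC(C)=CCc1c(OCOC)cc(OC(=O)N(C(C)C)[Si](C)(C)C(C)(C)C)c([Si](C)(C)C)c1OCOC | intermediate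
12 | 3,5-bis(methoxymethoxy)-4-(3-methylbut-2-en-1-yl)-2-(trimethylsilyl)phenyl N-isopropylcarbamate | CC(C)=CCc1c(OCOC)cc(OC(=O)NC(C)C)c([Si](C)(C)C)c1OCOC | intermediate
13 | 3,5-bis(methoxymethoxy)-4-(3-methylbut-2-en-1-yl)-2-(trimethylsilyl)phenol (formed in the flask as its amidinium salt) | CC(C)=CCc1c(OCOC)cc(O)c([Si](C)(C)C)c1OCOC | intermediate
14 | 3,5-bis(methoxymethoxy)-4-(3-methylbut-2-en-1-yl)-2-(trimethylsilyl)phenyl trifluoromethanesulfonate | CC(C)=CCc1c(OCOC)cc(OS(=O)(=O)C(F)(F)F)c([Si](C)(C)C)c1OCOC | intermediate
15 | 3-hydroxybenzaldehyde | O=Cc1cccc(O)c1 | starting material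
16 | 3-(methoxymethoxy)benzaldehyde | COCOc1cccc(C=O)c1 | intermediate
17 | lithium {[2-(dimethylamino)ethyl](methyl)amino}[3-(methoxymethoxy)phenyl]methanolate, racemic (formed in the flask) | COCOc1cccc(C(O[Li])N(C)CCN(C)C)c1 | intermediate
18 | 2-lithio derivative of 17 (formed in the flask) | COCOc1cccc(C(O[Li])N(C)CCN(C)C)c1[Li] | intermediate
19 | 2-prenyl derivative of 17, racemic (formed in the flask) | COCOc1cccc(C(O[Li])N(C)CCN(C)C)c1CC=C(C)C | intermediate
20 | 3-(methoxymethoxy)-2-(3-methylbut-2-en-1-yl)benzaldehyde | CC(C)=CCc1c(OCOC)cccc1C=O | intermediate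
21 | 3-(methoxymethoxy)-2-(3-methylbut-2-en-1-yl)benzoic acid | CC(C)=CCc1c(OCOC)cccc1C(=O)O | intermediate
22 | cesium 3-(methoxymethoxy)-2-(3-methylbut-2-en-1-yl)benzoate (formed in the flask) | CC(C)=CCc1c(OCOC)cccc1C(=O)[O-].[Cs+] | intermediate
23 | 3,5-bis(methoxymethoxy)-4-(3-methylbut-2-en-1-yl)benzyne, triple bond between C1' and C6' (formed in the flask) | COCOC1=C(CC=C(C)C)C(OCOC)=CC#C1 | intermediate
24 | 3,2',4'-tri-O-MOM cudraphenone D | CC(C)=CCc1c(OCOC)cccc1C(=O)c1c(O)cc(OCOC)c(CC=C(C)C)c1OCOC | intermediate
25 | cudraphenone D | CC(C)=CCc1c(O)cccc1C(=O)c1c(O)cc(O)c(CC=C(C)C)c1O | target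

**Step count**

Total: 12 steps. Longest linear sequence: 9 steps (steps 1 to 7, then 11 and 12); the ring A branch contributes steps 8 to 10.

**Steps most likely to fail**

Step 11. Several processes could divert the step:
- the aryl anion may be protonated before it reaches the ortho-substituted, hindered ester carbonyl, so that the sequence stops at O-arylation;
- the carboxylate may enter at the wrong aryne terminus;
- the product phenoxide may be arylated by a second aryne.

The fallback builds the ketone by carbonyl addition and oxidation, and sets out from phenol 7 and aldehyde 20. Phenol 7 is converted with NaH and MOMCl into 1,3,5-tris(methoxymethoxy)-2-(3-methylbut-2-en-1-yl)benzene F1. n-BuLi in THF at 0 °C metalates one of its two equivalent ring positions, each flanked by two MOM ethers, to give [2,4,6-tris(methoxymethoxy)-3-(3-methylbut-2-en-1-yl)phenyl]lithium F2. This adds to aldehyde 20 to give the racemic diarylmethanol F3. Dess–Martin periodinane (NaHCO3, CH2Cl2) oxidises it to the 3,2',4',6'-tetra-O-MOM ketone F4. Acid methanolysis as in step 12, now removing four MOM groups, comes back to the route at target 25.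

Step 6. Two processes could divert the step:
- deprotonation at the benzylic and allylic CH2 of the prenyl group, which lies between two coordinating MOM ethers, may compete with ring metalation;
- the silyl triflate used for N-silylation may open a MOM acetal.

The fallback replaces C–H deprotonation by halogen–lithium exchange and sets out from phenol 7. NBS (1.0 equiv, CH2Cl2, −78 °C) should brominate one of the two equivalent ring positions ortho to the hydroxyl, the electron-rich ring reacting faster than the trisubstituted olefin, to give 2-bromo-3,5-bis(methoxymethoxy)-4-(3-methylbut-2-en-1-yl)phenol F5. Hexamethyldisilazane converts it into the trimethylsilyl ether F6. n-BuLi at −78 °C exchanges bromine for lithium faster than any C–H is removed, and the aryllithium F7 undergoes the 1,3 oxygen-to-carbon silyl shift (retro-Brook rearrangement) to the lithium salt of silylphenol 13, where the route is rejoined. PhNTf2 added to the same flask gives triflate 14.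

Step 9. Three processes could divert the step:
- metalation may occur at C4 or C6 instead of C2;
- alkylation of the hindered aryllithium may be slow;
- prenyl bromide may be consumed by the excess n-BuLi.

The fallback moves the metalation to the acid oxidation level with the carboxylate as directing group, and sets out from aldehyde 16. Chlorite oxidation as in step 10 gives 3-(methoxymethoxy)benzoic acid F8. Lithium 2,2,6,6-tetramethylpiperidide (THF, 0 °C) removes the carboxyl proton and then the C2 proton between carboxylate and MOM ether to give lithium 2-lithio-3-(methoxymethoxy)benzoate F9. Alkylation with prenyl bromide 4 and careful acidification comes back to the route at acid 21.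

**Further compounds**

F1 | step 11 | 1,3,5-tris(methoxymethoxy)-2-(3-methylbut-2-en-1-yl)benzene | CC(C)=CCc1c(OCOC)cc(OCOC)cc1OCOC
F2 | step 11 | [2,4,6-tris(methoxymethoxy)-3-(3-methylbut-2-en-1-yl)phenyl]lithium | CC(C)=CCc1c(OCOC)cc(OCOC)c([Li])c1OCOC
F3 | step 11 | [3-(methoxymethoxy)-2-(3-methylbut-2-en-1-yl)phenyl][2,4,6-tris(methoxymethoxy)-3-(3-methylbut-2-en-1-yl)phenyl]methanol, racemic | CC(C)=CCc1c(OCOC)cccc1C(O)c1c(OCOC)cc(OCOC)c(CC=C(C)C)c1OCOC
F4 | step 11 | 3,2',4',6'-tetra-O-MOM cudraphenone D | CC(C)=CCc1c(OCOC)cccc1C(=O)c1c(OCOC)cc(OCOC)c(CC=C(C)C)c1OCOC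
F5 | step 6 | 2-bromo-3,5-bis(methoxymethoxy)-4-(3-methylbut-2-en-1-yl)phenol | CC(C)=CCc1c(OCOC)cc(O)c(Br)c1OCOC
F6 | step 6 | [2-bromo-3,5-bis(methoxymethoxy)-4-(3-methylbut-2-en-1-yl)phenoxy]trimethylsilane | CC(C)=CCc1c(OCOC)cc(O[Si](C)(C)C)c(Br)c1OCOC
F7 | step 6 | [2,4-bis(methoxymethoxy)-3-(3-methylbut-2-en-1-yl)-6-(trimethylsilyloxy)phenyl]lithium | CC(C)=CCc1c(OCOC)cc(O[Si](C)(C)C)c([Li])c1OCOC
F8 | step 9 | 3-(methoxymethoxy)benzoic acid | COCOc1cccc(C(=O)O)c1
F9 | step 9 | lithium 2-lithio-3-(methoxymethoxy)benzoate | COCOc1cccc(C(=O)O[Li])c1[Li]
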